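**Retrosynthetic overview**

1. Skeleton numbering used throughout: enone bridge C1(=O)–C2=C3(Me)–C4; cyclobutane C4–C5–C11–C10(Me); seven-membered ring C5–C6(Me2)–C7(O)–C8–C9(O)–C10–C11.
2. The strategy rests on C5 and C10, the two cyclobutane carbons that flank C11, carrying the two ends of the four-carbon chain C6–C9. The seven-membered ring is therefore cut at C5–C6 and C9–C10 into a C5–C11–C10 oxyallyl cation of a cyclobutanone and the diene C6=C7–C8=C9 ([4+3]).
3. The cyclobutane is purchased (3-oxocyclobutane-1-carboxylic acid) and desymmetrised by enantioselective enolsilylation. Its C4 Weinreb amide steers the diene to the opposite face and later becomes the C3 methyl ketone.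
4. The six-membered enone ring is closed last: C11 ketone to C11–CHO to β-ketophosphonate, then intramolecular Horner–Wadsworth–Emmons reaction (C2=C3) across C4 and C11.
5. Endgame: an Evans–Tishchenko reduction with tiglic aldehyde sets C7 trans to C9 and places the tiglate on O9, then O7 is isovalerylated. Ring order: cyclobutane (purchased), seven-membered ring (step 8), cyclohexenone (step 14).

Key step: step 8

Assumption: in step 2 the (R,R)-amide is taken to remove the proton that leads to (S)-3; the sense of induction would be checked on the first run and the (S,S)-amide used if it is opposite.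

**Route**

Step 1
Reactants: 1 3-oxocyclobutane-1-carboxylic acid
Product: 2 N-methoxy-N-methyl-3-oxocyclobutane-1-carboxamide
Conditions: CDI, CH2Cl2, rt; then MeNHOMe·HCl
Reagents that add atoms: N,O-dimethylhydroxylamine hydrochloride, CNOC.Cl
Why: Weinreb amide formation through the acyl imidazolide; the amide is preferred to an ester because its C4–H is less acidic and it later gives the methyl ketone in one step.

Step 2
Reactants: 2 N-methoxy-N-methyl-3-oxocyclobutane-1-carboxamide
Product: 3 (S)-N-methoxy-N-methyl-3-(trimethylsilyloxy)cyclobut-2-ene-1-carboxamide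
Conditions: (R,R)-bis(1-phenylethyl)amine, n-BuLi, TMSCl (in situ), THF, −100 °C
Reagents that add atoms: chlorotrimethylsilane, C[Si](C)(C)Cl
Why: Enantioselective deprotonation of a prochiral 3-substituted cyclobutanone by a C2-symmetric chiral lithium amide with in situ silylation distinguishes the two enantiotopic α-methylenes and so sets C4, the only stereocentre that survives into the key step.

Step 3
Reactants: 3 (S)-N-methoxy-N-methyl-3-(trimethylsilyloxy)cyclobut-2-ene-1-carboxamide
Product: 4 (1S,2R)-N-methoxy-N,2-dimethyl-3-oxocyclobutane-1-carboxamide (methyl trans to the amide)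
Conditions: BnMe3N+ F−, MeI, 4 Å MS, THF, 0 °C
Reagents that add atoms: iodomethane, CI
Why: Fluoride-mediated alkylation of a silyl enol ether through its ammonium enolate should place the methyl group regiospecifically on the former enol carbon C10, anti to the amide, without touching the Weinreb amide.

Step 4
Reactants: 4 (1S,2R)-N-methoxy-N,2-dimethyl-3-oxocyclobutane-1-carboxamide
Product: 5 (1R,2R)-2-chloro-N-methoxy-N,2-dimethyl-3-oxocyclobutane-1-carboxamide (chlorine trans to the amide)
Conditions: SO2Cl2, CH2Cl2, 0 °C
Reagents that add atoms: sulfuryl chloride, O=S(=O)(Cl)Cl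
Why: α-Chlorination of an unsymmetrical ketone with SO2Cl2 goes through the more substituted enol, so chlorine should enter at the methyl-bearing C10 from the face opposite the amide; either C10 epimer would ionise to the same cation.

Step 5
Reactants: 6 4-methylpent-1-yn-3-ol
Product: 7 4-methylpent-1-yn-3-one
Conditions: MnO2, CH2Cl2, rt
Reagents that add atoms: none
Why: MnO2 oxidation of a propargylic alcohol to the ynone.

Step 6
Reactants: 7 4-methylpent-1-yn-3-one; 8 4-methoxybenzyl alcohol
Product: 9 (E)-1-(4-methoxybenzyloxy)-4-methylpent-1-en-3-one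
Conditions: DABCO (10 mol %), CH2Cl2, 0 °C → rt
Reagents that add atoms: none
Why: Amine-catalysed oxa-Michael addition of an alcohol to a terminal ynone should give the (E)-β-alkoxy enone.

Step 7
Reactants: 9 (E)-1-(4-methoxybenzyloxy)-4-methylpent-1-en-3-one
Product: 10 (E)-1-(4-methoxybenzyloxy)-3-(tert-butyldimethylsilyloxy)-4-methylpenta-1,3-diene
Conditions: TBSOTf, Et3N, Et2O, 0 °C
Reagents that add atoms: tert-butyldimethylsilyl trifluoromethanesulfonate, CC(C)(C)[Si](C)(C)OS(=O)(=O)C(F)(F)F
Why: Soft enolisation with silyl triflate and amine; the isopropyl methine is the only enolisable position, so the 2-silyloxydiene forms with the (E)-enol ether untouched.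

Step 8
Reactants: 5 (1R,2R)-2-chloro-N-methoxy-N,2-dimethyl-3-oxocyclobutane-1-carboxamide; 10 (E)-1-(4-methoxybenzyloxy)-3-(tert-butyldimethylsilyloxy)-4-methylpenta-1,3-diene
Product: 13 bicyclo[4.1.1]oct-3-en-8-one cycloadduct (C11 ketone; C4 Weinreb amide anti to the C6–C9 bridge; C9 OPMB turned toward C11; C7=C8 TBS enol ether; C6 Me2; C10 Me), via oxyallyl cation 11 (not isolated), via zwitterion 12 (not isolated)
Conditions: NaOCH2CF3 (1.5 equiv), CF3CH2OH, 0 °C → rt, 10 (2.5 equiv)
Reagents that add atoms: none
Why: Proposed new method: trifluoroethoxide enolises 5 toward C5 and chloride leaves from the tertiary carbon C10 to give the 2-oxidocyclobutenyl (oxyallyl) cation 11; the closest known reaction type is the base-induced [4+3] cycloaddition of α-chlorocyclopentanones and α-chlorocyclohexanones with dienes and furans in trifluoroethanol, which has not been shown for a cyclobutanone. The nucleophilic terminus C6 of the silyloxydiene attacks the unsubstituted terminus C5 to give zwitterion 12, and its enolate carbon C10 then closes on the oxocarbenium carbon C9, so the seven-membered ring forms by a stepwise two-bond annulation that ends in an enolate-to-oxocarbenium ring closure. C5 and C10 are set by approach of the diene to the face of the planar cation anti to the C4 carboxamide, the only stereocentre of 11, which also carries the absolute configuration. C9 follows from the (E)-enol ether and a compact arrangement in which the diene lies under the C11 oxygen, favoured by attraction between the enolate oxygen and the cationic diene carbons. The regiochemistry (C6 to C5, C9 to C10) is secured by sterics, because the alternative would join the two fully substituted carbons C6 and C10. The step needs ionisation to outrun alkoxide addition to the carbonyl (semibenzilic ring contraction), which the weakly nucleophilic ionising solvent and the tertiary chloride favour, and the amide keeps C4–H much less acidic than C5–H.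

Step 9
Reactants: 13 bicyclo[4.1.1]oct-3-en-8-one cycloadduct
Product: 14 C11-methylene compound (exocyclic C11=CH2; other groups as in 13)
Conditions: Ph3PCH3Br, KN(SiMe3)2, THF, 0 → 40 °C
Reagents that add atoms: methyltriphenylphosphonium bromide, C[P+](c1ccccc1)(c1ccccc1)c1ccccc1.[Br-]
Why: Wittig methylenation of the strained, non-enolisable cyclobutanone with the smallest ylide, made without alkoxide so that the silyl enol ether and the amide should survive.

Step 10
Reactants: 14 C11-methylene compound
Product: 16 C11-hydroxymethyl compound (CH2OH mainly syn to the C6–C9 bridge), via alkylborane 15 (not isolated)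
Conditions: 9-BBN, THF, 0 °C → rt; then H2O2, aq. NaOH, 0 °C
Reagents that add atoms: hydrogen peroxide, OO
Why: Anti-Markovnikov hydroboration–oxidation, selective for the 1,1-disubstituted alkene over the hindered silyl enol ether; boron adds to the outer carbon and hydrogen to C11 from the face anti to the four-carbon bridge, so C1 is expected mainly syn to that bridge at this stage.

Step 11
Reactants: 16 C11-hydroxymethyl compound
Product: 18 C11 aldehyde (formyl anti to the C6–C9 bridge; cis to the C4 amide across the cyclobutane), via syn aldehyde 17 (not isolated)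
Conditions: DMP, pyridine, CH2Cl2, 0 °C; then DBU (0.2 equiv), rt
Reagents that add atoms: none
Why: Dess–Martin oxidation followed by base-mediated epimerisation through the enolate, which is expected to move the formyl group out of the position pressed against C6–Me and C9–O into the position anti to the bridge, the C11 configuration of the target.

Step 12
Reactants: 18 C11 aldehyde
Product: 19 β-ketophosphonate (C11–C1(=O)–C2H2–P(O)(OMe)2; C4 Weinreb amide)
Conditions: N2CHP(O)(OMe)2, SnCl2 (20 mol %), CH2Cl2, rt
Reagents that add atoms: dimethyl (diazomethyl)phosphonate, COP(=O)(OC)C=[N+]=[N-]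
Why: Roskamp-type homologation: SnCl2-catalysed addition of the diazomethylphosphonate to the aldehyde, 1,2-hydride shift and loss of N2 give the β-ketophosphonate under neutral conditions that leave amide, silyl enol ether and C11 untouched.

Step 13
Reactants: 19 β-ketophosphonate
Product: 20 keto phosphonate methyl ketone (C4–C3(=O)CH3; C11–C(=O)CH2P(O)(OMe)2)
Conditions: MeMgBr (3 equiv), THF, −20 → 0 °C; aq. NH4Cl
Reagents that add atoms: methylmagnesium bromide, C[Mg]Br
Why: The first equivalent of Grignard reagent deprotonates the β-ketophosphonate and so protects it as its magnesium enolate, and the chelated Weinreb amide then accepts one methyl group to give the methyl ketone on work-up.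

Step 14
Reactants: 20 keto phosphonate methyl ketone
Product: 21 tricyclic enone (C1 enone; C7=C8 TBS enol ether; C9 OPMB)
Conditions: K2CO3, 18-crown-6, toluene, 80 °C
Reagents that add atoms: none
Why: Intramolecular Horner–Wadsworth–Emmons reaction of the β-ketophosphonate with the methyl ketone forms C2=C3 and closes the six-membered enone ring across the cis-1,3 positions C4 and C11; only the cis arrangement can close, any C4 or C11 epimer should be returned to it by enolisation under the basic conditions, and both centres then become locked bridgeheads.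

Step 15
Reactants: 21 tricyclic enone
Product: 22 tricyclic enone C7 ketone (C9 OPMB)
Conditions: TBAF, AcOH, THF, 0 °C
Reagents that add atoms: none
Why: Buffered fluoride cleavage of the silyl enol ether should give the C7 ketone without base-induced β-elimination of the C9 ether.

Step 16
Reactants: 22 tricyclic enone C7 ketone
Product: 23 β-hydroxy ketone (C9–OH; C7 ketone)
Conditions: DDQ, CH2Cl2/pH 7 buffer, 0 °C
Reagents that add atoms: none
Why: Oxidative cleavage of the 4-methoxybenzyl ether with DDQ; the enone and the saturated ketone are inert and no electron-rich alkene remains.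

Step 17
Reactants: 23 β-hydroxy ketone
Product: 24 C9 tiglate C7 alcohol (C7–OH trans to C9–O)
Conditions: (E)-2-methylbut-2-enal (6 equiv), SmI2 (30 mol %), THF, −10 °C
Reagents that add atoms: (E)-2-methylbut-2-enal, C/C=C(\C)C=O
Why: Evans–Tishchenko reduction: the samarium-bound hemiacetal formed from the C9 hydroxyl and the aldehyde delivers hydride intramolecularly to C7 on the face of the C9 oxygen, which should give the 1,3-anti (trans) diol with the tigloyl group already on O9 and the C7 hydroxyl free.

Step 18
Reactants: 24 C9 tiglate C7 alcohol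
Product: 25 CNP0194415.1 (C9 tiglate; C7 isovalerate)
Conditions: 3-methylbutanoyl chloride, pyridine, DMAP, CH2Cl2, 0 °C → rt
Reagents that add atoms: 3-methylbutanoyl chloride, CC(C)CC(=O)Cl
Why: DMAP-catalysed acylation of the remaining hindered secondary alcohol; the 1,3-trans relationship should prevent acyl migration.

**Compound list**

1 | 3-oxocyclobutane-1-carboxylic acid | O=C1CC(C(=O)O)C1 | starting material
2 | N-methoxy-N-methyl-3-oxocyclobutane-1-carboxamide | CON(C)C(=O)C1CC(=O)C1 | intermediate
3 | (S)-N-methoxy-N-methyl-3-(trimethylsilyloxy)cyclobut-2-ene-1-carboxamide | CON(C)C(=O)[C@H]1CC(O[Si](C)(C)C)=C1 | intermediate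
4 | (1S,2R)-N-methoxy-N,2-dimethyl-3-oxocyclobutane-1-carboxamide | CON(C)C(=O)[C@H]1CC(=O)[C@@H]1C | intermediate
5 | (1R,2R)-2-chloro-N-methoxy-N,2-dimethyl-3-oxocyclobutane-1-carboxamide | CON(C)C(=O)[C@H]1CC(=O)[C@]1(C)Cl | intermediate
6 | 4-methylpent-1-yn-3-ol (racemic) | CC(C)C(O)C#C | starting material
7 | 4-methylpent-1-yn-3-one | CC(C)C(=O)C#C | intermediate
8 | 4-methoxybenzyl alcohol | COc1ccc(CO)cc1 | starting material
9 | (E)-1-(4-methoxybenzyloxy)-4-methylpent-1-en-3-one | CC(C)C(=O)/C=C/OCc1ccc(OC)cc1 | intermediate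
10 | (E)-1-(4-methoxybenzyloxy)-3-(tert-butyldimethylsilyloxy)-4-methylpenta-1,3-diene | CC(C)=C(O[Si](C)(C)C(C)(C)C)/C=C/OCc1ccc(OC)cc1 | intermediate
11 | 2-oxidocyclobutenyl (oxyallyl) cation from 5, C4 amide retained | CON(C)C(=O)[C@H]1C=C([O-])[C+]1C | intermediate
12 | zwitterion after C5–C6 bond formation (C10–C11 enolate; C9 oxocarbenium) | COc1ccc(C[O+]=C/C=C(/O[Si](C)(C)C(C)(C)C)C(C)(C)[C@@H]2C([O-])=C(C)[C@H]2C(=O)N(C)OC)cc1 | intermediate
13 | bicyclo[4.1.1]oct-3-en-8-one cycloadduct (C11 ketone, C4 Weinreb amide, C9 OPMB, C7 OTBS enol ether) | COc1ccc(CO[C@@H]2C=C(O[Si](C)(C)C(C)(C)C)C(C)(C)[C@@H]3C(=O)[C@@]2(C)[C@H]3C(=O)N(C)OC)cc1 | intermediate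
14 | C11-methylene compound | COc1ccc(CO[C@@H]2C=C(O[Si](C)(C)C(C)(C)C)C(C)(C)[C@@H]3C(=C)[C@@]2(C)[C@H]3C(=O)N(C)OC)cc1 | intermediate
15 | B-alkyl-9-borabicyclo[3.3.1]nonane adduct of 14 | COc1ccc(CO[C@@H]2C=C(O[Si](C)(C)C(C)(C)C)C(C)(C)[C@@H]3[C@H](CB4C5CCCC4CCC5)[C@@]2(C)[C@H]3C(=O)N(C)OC)cc1 | intermediate
16 | C11-hydroxymethyl compound (CH2OH syn to the C6–C9 bridge) | COc1ccc(CO[C@@H]2C=C(O[Si](C)(C)C(C)(C)C)C(C)(C)[C@@H]3[C@H](CO)[C@@]2(C)[C@H]3C(=O)N(C)OC)cc1 | intermediate
17 | C11 aldehyde, formyl syn to the C6–C9 bridge | COc1ccc(CO[C@@H]2C=C(O[Si](C)(C)C(C)(C)C)C(C)(C)[C@@H]3[C@H](C=O)[C@@]2(C)[C@H]3C(=O)N(C)OC)cc1 | intermediate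
18 | C11 aldehyde, formyl anti to the C6–C9 bridge (cis to the C4 amide) | COc1ccc(CO[C@@H]2C=C(O[Si](C)(C)C(C)(C)C)C(C)(C)[C@@H]3[C@@H](C=O)[C@@]2(C)[C@H]3C(=O)N(C)OC)cc1 | intermediate
19 | β-ketophosphonate with C4 Weinreb amide | COc1ccc(CO[C@@H]2C=C(O[Si](C)(C)C(C)(C)C)C(C)(C)[C@@H]3[C@@H](C(=O)CP(=O)(OC)OC)[C@@]2(C)[C@H]3C(=O)N(C)OC)cc1 | intermediate
20 | β-ketophosphonate with C4 acetyl | COc1ccc(CO[C@@H]2C=C(O[Si](C)(C)C(C)(C)C)C(C)(C)[C@@H]3[C@@H](C(=O)CP(=O)(OC)OC)[C@@]2(C)[C@H]3C(C)=O)cc1 | intermediate
21 | tricyclic enone (C7 OTBS enol ether, C9 OPMB) | COc1ccc(CO[C@@H]2C=C(O[Si](C)(C)C(C)(C)C)C(C)(C)[C@@H]3[C@H]4C(=O)C=C(C)[C@@H]3[C@]42C)cc1 | intermediate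
22 | tricyclic enone C7 ketone (C9 OPMB) | COc1ccc(CO[C@@H]2CC(=O)C(C)(C)[C@@H]3[C@H]4C(=O)C=C(C)[C@@H]3[C@]42C)cc1 | intermediate
23 | tricyclic β-hydroxy ketone (C9–OH, C7 ketone) | O[C@@H]1CC(=O)C(C)(C)[C@@H]2[C@H]3C(=O)C=C(C)[C@@H]2[C@]31C | intermediate
24 | C9 tiglate C7 alcohol | C/C=C(\C)C(=O)O[C@@H]1C[C@@H](O)C(C)(C)[C@@H]2[C@H]3C(=O)C=C(C)[C@@H]2[C@]31C | intermediate
25 | CNP0194415.1 | C/C=C(\C)C(=O)O[C@@H]1C[C@@H](OC(=O)CC(C)C)C(C)(C)[C@@H]2[C@H]3C(=O)C=C(C)[C@@H]2[C@]31C | target

**Step count and risks**

Total step count: 18. Longest linear sequence: 15 steps (steps 1–4 and 8–18).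

Steps most likely to fail:

1. Step 8 (proposed new method). Alkoxide addition to the cyclobutanone carbonyl followed by 1,2-shift (ring contraction) may outrun ionisation, the solvent may capture the cation or desilylate the diene, or the first bond may form without ring closure. The fallback reverses the polarity and forms the two bonds one after the other by known reactions; it sets out from 10 and 4 and returns at 13. Bromination of 10 with NBS at its nucleophilic terminus C6 gives the tertiary bromo enone F1. Kinetic enolsilylation of 4 (LiN(iPr)2, TMSCl, −78 °C) gives the C5 silyl enol ether F2. Photoredox radical alkylation of F2 with F1 (Ru(bpy)3Cl2, visible light, MeCN) joins C5 to C6 anti to the amide and gives the 1,4-diketone F3. Soft enolisation (TMSOTf, Et3N) on the less shielded side gives the C10 silyl enol ether F4. TMSOTf-catalysed intramolecular Mukaiyama–Michael addition onto the β-alkoxy enone closes C9–C10 and gives, after work-up, the bicyclic diketone F5. TBSOTf and Et3N, with only C8 enolisable, then give 13.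

2. Step 17. The conjugated aldehyde may transfer hydride sluggishly, or the β-hydroxy ketone may undergo retro-aldol cleavage on the Lewis-acidic samarium alkoxide. The fallback sets out from 23 and returns at 24. Hydroxyl-directed reduction with Me4NBH(OAc)3 in MeCN/AcOH at −20 °C (Saksena–Evans reduction) gives the trans-diol F6. Yamaguchi esterification with one equivalent of tiglic acid then acylates the C9 hydroxyl, which is less shielded than the C7 hydroxyl next to the gem-dimethyl carbon.

3. Step 14. The two arms may fail to reach the strained bicyclo[3.1.1]heptenone: epimerisation at C11 may be slow, or aldol and acyl-transfer pathways of the phosphonate anion may compete. The fallback closes the ring by metathesis; it sets out from 18 and returns at 21. Vinylmagnesium bromide at −78 °C followed by MeMgBr at 0 °C in one flask gives the allylic alcohol methyl ketone F7. Wittig methylenation of the ketone gives the isopropenyl compound F8. Dess–Martin oxidation gives the dienone F9. Ring-closing metathesis with second-generation Hoveyda–Grubbs catalyst in toluene at 80 °C then forms C2=C3.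

Further compounds
F1 | step 8 | (E)-4-bromo-1-(4-methoxybenzyloxy)-4-methylpent-1-en-3-one | CC(C)(Br)C(=O)/C=C/OCc1ccc(OC)cc1
F2 | step 8 | C5 trimethylsilyl enol ether of 4 | CON(C)C(=O)[C@H]1C=C(O[Si](C)(C)C)[C@@H]1C
F3 | step 8 | 1,4-diketone with C5–C6 bond and pendant β-alkoxy enone | CON(C)C(=O)[C@H]1[C@H](C(C)(C)C(=O)/C=C/OCc2ccc(OC)cc2)C(=O)[C@@H]1C
F4 | step 8 | C10 trimethylsilyl enol ether of F3 | CON(C)C(=O)[C@H]1[C@H](C(C)(C)C(=O)/C=C/OCc2ccc(OC)cc2)C(O[Si](C)(C)C)=C1C
F5 | step 8 | bicyclo[4.1.1]octane-3,8-dione (C7 and C11 ketones, C9 OPMB, C4 Weinreb amide) | COc1ccc(CO[C@@H]2CC(=O)C(C)(C)[C@@H]3C(=O)[C@@]2(C)[C@H]3C(=O)N(C)OC)cc1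
F6 | step 17 | tricyclic enone trans-7,9-diol | O[C@@H]1C[C@@H](O)C(C)(C)[C@@H]2[C@H]3C(=O)C=C(C)[C@@H]2[C@]31C
F7 | step 14 | C11 1-hydroxyallyl, C4 acetyl compound | COc1ccc(CO[C@@H]2C=C(O[Si](C)(C)C(C)(C)C)C(C)(C)[C@@H]3[C@@H](C(O)C=C)[C@@]2(C)[C@H]3C(C)=O)cc1
F8 | step 14 | C11 1-hydroxyallyl, C4 isopropenyl compound | COc1ccc(CO[C@@H]2C=C(O[Si](C)(C)C(C)(C)C)C(C)(C)[C@@H]3[C@@H](C(O)C=C)[C@@]2(C)[C@H]3C(C)=C)cc1
F9 | step 14 | C11 acryloyl, C4 isopropenyl compound | COc1ccc(CO[C@@H]2C=C(O[Si](C)(C)C(C)(C)C)C(C)(C)[C@@H]3[C@@H](C(=O)C=C)[C@@]2(C)[C@H]3C(C)=C)cc1
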